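**Retrosynthetic overview**
- Target (1'R; exocyclic Br trans to the ring oxygen, 5E): the last step is O-acetylation of the corresponding hydroxy lactone.
- The butenolide, the only ring of the target, is closed in step 5 by forming the O1–C5 bond: 5-exo-dig anti-bromolactonisation of a 3-bromo-2-en-4-ynoic acid, which also sets the E-bromomethylidene group.
- The enynoic acid comes from a 4-bromo-5-hydroxybutenolide (lactol) by one-carbon alkyne homologation. This lactol ring forms in step 3 and is reopened in step 4; it locks CO2H cis to the future alkyne.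
- The lactol comes from an enantioselective three-component bromo-aldol of a 4,4-diethoxybut-2-ynoate, TMSBr and butanal (C–C bond, C–Br bond, stereocentre, alkene geometry).
- The ynoate comes from 3,3-diethoxyprop-1-yne and Boc2O.

Assumption: the sense of induction in step 2 is taken from the usual aldehyde-binding model of this catalyst family; if the first run gives the 1S alcohol, the (R)-catalyst is used and nothing else changes.

**Step 1**
Reactants: 1 3,3-diethoxyprop-1-yne
Product: 3 tert-butyl 4,4-diethoxybut-2-ynoate, via lithium acetylide 2 (not isolated)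
Conditions: n-BuLi, THF, −78 °C; then Boc2O, −78 → 0 °C; water
Reagents that add atoms: di-tert-butyl dicarbonate, CC(C)(C)OC(=O)OC(=O)OC(C)(C)C
Why: The lithium acetylide is acylated at carbon by Boc2O (acetylide alkoxycarbonylation), a standard route to tert-butyl ynoates that leaves the base-stable acetal untouched; no stereocentre is formed.

**Step 2**
Reactants: 3 tert-butyl 4,4-diethoxybut-2-ynoate; 4 butanal
Product: 7 tert-butyl (2E)-3-bromo-4,4-diethoxy-2-[(1R)-1-hydroxybutyl]but-2-enoate, via silyl allenolate 5 (not isolated), via aldol silyl ether 6 (not isolated)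
Conditions: TMSBr (1.3 equiv), (S)-1-(2-methylphenyl)-3,3-diphenyltetrahydro-1H,3H-pyrrolo[1,2-c][1,3,2]oxazaborole·HN(SO2CF3)2 (20 mol %), CH2Cl2, −78 → −40 °C; then aq. citric acid, 0 °C
Reagents that add atoms: bromotrimethylsilane, C[Si](C)(C)Br
Why: Proposed new method: TMSBr adds 1,4 to ynoate 3 to give silyl allenolate 5, which attacks the oxazaborolidinium-bound butanal in a Mukaiyama-type aldol at C2 in the plane of the C3 substituents and anti to the bulky diethoxymethyl group (so Br ends cis to the carbinol and the ester cis to the acetal, 2E), on the aldehyde Si face left open by the catalyst (so 1R), and the silyl ether 6 is cleaved by the citric acid work-up; the closest known reaction type is the oxazaborolidinium-catalysed three-component halo-aldol coupling of iodotrimethylsilane, propiolate esters and aldehydes to β-iodo Morita–Baylis–Hillman esters, extended here to bromide and to a β-substituted ynoate.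

**Step 3**
Reactants: 7 tert-butyl (2E)-3-bromo-4,4-diethoxy-2-[(1R)-1-hydroxybutyl]but-2-enoate
Product: 9 4-bromo-5-hydroxy-3-[(1R)-1-hydroxybutyl]furan-2(5H)-one, via formyl acid 8 (not isolated)
Conditions: CF3CO2H/H2O (4:1), CH2Cl2, 0 °C → rt
Reagents that add atoms: water, O
Why: Acidolysis removes the tert-butyl ester and hydrolyses the acetal, and because formyl and carboxyl groups are cis on the double bond the free formyl acid 8 closes to the pseudo-acid lactol (ring–chain tautomerism as in mucobromic acid), which fixes the alkene geometry without involving the carbinol centre.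

**Step 4**
Reactants: 9 4-bromo-5-hydroxy-3-[(1R)-1-hydroxybutyl]furan-2(5H)-one
Product: 12 (2E)-3-bromo-2-[(1R)-1-hydroxybutyl]pent-2-en-4-ynoic acid, via potassium formyl carboxylate 10 (not isolated), via potassium enynoate 11 (not isolated)
Conditions: dimethyl (1-diazo-2-oxopropyl)phosphonate, K2CO3, MeOH, 0 °C → rt; then 1 M HCl to pH 3
Reagents that add atoms: dimethyl (1-diazo-2-oxopropyl)phosphonate, CC(=O)C(=[N+]=[N-])P(=O)(OC)OC
Why: In K2CO3/MeOH the lactol is deprotonated and opens to the potassium salt 10 of the formyl acid, whose aldehyde undergoes Seyferth–Gilbert homologation in the Ohira–Bestmann form (Horner–Wadsworth–Emmons addition, loss of N2, 1,2-hydrogen shift) to the potassium enynoate 11 with the alkyne necessarily cis to the carboxylate; HCl then gives the free acid, and C1' is untouched throughout.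

**Step 5**
Reactants: 12 (2E)-3-bromo-2-[(1R)-1-hydroxybutyl]pent-2-en-4-ynoic acid
Product: 13 (5E)-4-bromo-5-(bromomethylidene)-3-[(1R)-1-hydroxybutyl]furan-2(5H)-one
Conditions: NBS, KHCO3, Bu4NOH (cat.), CH2Cl2/H2O, 0 °C, dark
Reagents that add atoms: N-bromosuccinimide, O=C1CCC(=O)N1Br
Why: Bromo-enol-lactonisation, in which the carboxylate opens the NBS-derived bromonium ion of the terminal alkyne at the internal carbon (5-exo-dig) and anti to bromine, puts Br trans to the ring oxygen and syn to C4 (5E), as is established for 4-pentynoic and (Z)-2-en-4-ynoic acids; the stereocentre is not touched.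

**Step 6**
Reactants: 13 (5E)-4-bromo-5-(bromomethylidene)-3-[(1R)-1-hydroxybutyl]furan-2(5H)-one
Product: 14 (1R)-1-[(5E)-4-bromo-5-(bromomethylidene)-2-oxo-2,5-dihydrofuran-3-yl]butyl acetate (acetoxyfimbrolide)
Conditions: Ac2O, Sc(OTf)3 (1 mol %), MeCN, −20 °C, dark
Reagents that add atoms: acetic anhydride, CC(=O)OC(C)=O
Why: Lewis-acid-catalysed esterification acylates the oxygen only, so C1' keeps its R configuration, and it avoids nucleophilic amine bases that could attack the 4-bromobutenolide.

**Compound list**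
1 | 3,3-diethoxyprop-1-yne | C#CC(OCC)OCC | starting material
2 | lithium 3,3-diethoxyprop-1-yn-1-ide | [Li]C#CC(OCC)OCC | intermediate
3 | tert-butyl 4,4-diethoxybut-2-ynoate | CCOC(OCC)C#CC(=O)OC(C)(C)C | intermediate
4 | butanal | CCCC=O | starting material
5 | [(3-bromo-1-tert-butoxy-4,4-diethoxybuta-1,2-dien-1-yl)oxy]trimethylsilane (silyl allenolate) | CCOC(OCC)C(Br)=C=C(O[Si](C)(C)C)OC(C)(C)C | intermediate
6 | tert-butyl (2E)-3-bromo-4,4-diethoxy-2-[(1R)-1-(trimethylsilyloxy)butyl]but-2-enoate | CCC[C@@H](O[Si](C)(C)C)/C(C(=O)OC(C)(C)C)=C(\Br)C(OCC)OCC | intermediate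
7 | tert-butyl (2E)-3-bromo-4,4-diethoxy-2-[(1R)-1-hydroxybutyl]but-2-enoate | CCC[C@@H](O)/C(C(=O)OC(C)(C)C)=C(\Br)C(OCC)OCC | intermediate
8 | (2E)-3-bromo-2-[(1R)-1-hydroxybutyl]-4-oxobut-2-enoic acid | CCC[C@@H](O)/C(C(O)=O)=C(\Br)C=O | intermediate
9 | 4-bromo-5-hydroxy-3-[(1R)-1-hydroxybutyl]furan-2(5H)-one (both C5 epimers) | CCC[C@@H](O)C1=C(Br)C(O)OC1=O | intermediate
10 | potassium (2E)-3-bromo-2-[(1R)-1-hydroxybutyl]-4-oxobut-2-enoate | CCC[C@@H](O)/C(C(=O)[O-])=C(\Br)C=O.[K+] | intermediate
11 | potassium (2E)-3-bromo-2-[(1R)-1-hydroxybutyl]pent-2-en-4-ynoate | CCC[C@@H](O)/C(C(=O)[O-])=C(\Br)C#C.[K+] | intermediate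
12 | (2E)-3-bromo-2-[(1R)-1-hydroxybutyl]pent-2-en-4-ynoic acid (CO2H cis to ethynyl) | CCC[C@@H](O)/C(C(O)=O)=C(\Br)C#C | intermediate
13 | (5E)-4-bromo-5-(bromomethylidene)-3-[(1R)-1-hydroxybutyl]furan-2(5H)-one | CCC[C@@H](O)C1=C(Br)/C(=C\Br)OC1=O | intermediate
14 | (1R)-1-[(5E)-4-bromo-5-(bromomethylidene)-2-oxo-2,5-dihydrofuran-3-yl]butyl acetate | CCC[C@@H](OC(C)=O)C1=C(Br)/C(=C\Br)OC1=O | target

**Total steps:** 6. **Longest linear sequence:** 6 steps (1 → 14).

**Steps most likely to fail**

Step 2 (the proposed new step). TMSBr may add too slowly to the β-substituted ynoate at low temperature, may erode the acetal or the tert-butyl ester on warming, or the enantioselectivity or its sense may fall short. The fallback uses known chemistry, sets out from butanal 4 and comes back at lactol 9. Butanal 4 takes up a 3-furyl group from 3-furyl(butyl)zinc (from 3-bromofuran, n-BuLi, ZnCl2 and a second equivalent of n-BuLi) under catalysis by the enantiomer of 3-exo-morpholinoisoborneol that gives the R carbinol, affording (1R)-1-(furan-3-yl)butan-1-ol F1. Alkoxide-directed lithiation at C2 (n-BuLi, 2.2 equiv, THF, 0 °C) and Me3SiCl (2.5 equiv) give trimethyl{(1R)-1-[2-(trimethylsilyl)furan-3-yl]butoxy}silane F2, and K2CO3 in MeOH removes the O-silyl group to give (1R)-1-[2-(trimethylsilyl)furan-3-yl]butan-1-ol F3. Singlet-oxygen oxidation (O2, hν, 5,10,15,20-tetraphenylporphyrin, CH2Cl2, −78 °C; then water), in which the silyl-bearing carbon becomes the lactone carbonyl, gives 5-hydroxy-3-[(1R)-1-hydroxybutyl]furan-2(5H)-one F4. Br2 (CH2Cl2, 0 °C) adds across the ring double bond to give 3,4-dibromo-5-hydroxy-3-[(1R)-1-hydroxybutyl]oxolan-2-one F5, and Et3N then removes HBr (the C4 hydrogen, alpha to the masked aldehyde, and the C3 bromine) to give 9.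

Step 4. The lactol may open sluggishly, or methoxide may damage the bromo-enal carboxylate before homologation. The fallback sets out from 7 and comes back at 12. Pyridinium p-toluenesulfonate in wet acetone unmasks only the acetal to give tert-butyl (2E)-3-bromo-2-[(1R)-1-hydroxybutyl]-4-oxobut-2-enoate F6. This neutral enal ester is homologated under aprotic Colvin conditions (Me3SiCHN2, LiN(i-Pr)2, THF, −78 °C → rt) to tert-butyl (2E)-3-bromo-2-[(1R)-1-hydroxybutyl]pent-2-en-4-ynoate F7. CF3CO2H (CH2Cl2, 0 °C) then frees acid 12.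

Step 5. The electron-poor alkyne may react slowly, 6-endo closure to a pyranone may compete, or light may isomerise the E-bromide. The fallback sets out from 12 and comes back at 13. Br2 (1 equiv, CH2Cl2, −78 °C) adds anti across the terminal alkyne to give (2E,4E)-3,4,5-tribromo-2-[(1R)-1-hydroxybutyl]penta-2,4-dienoic acid F8. CuI/1,10-phenanthroline with Cs2CO3 (intramolecular O-vinylation of the carboxylic acid with retention at the vinyl carbon) then closes the five-membered enol lactone to 13.

**Further compounds**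
F1 | step 2 | (1R)-1-(furan-3-yl)butan-1-ol | CCC[C@@H](O)c1ccoc1
F2 | step 2 | trimethyl{(1R)-1-[2-(trimethylsilyl)furan-3-yl]butoxy}silane | CCC[C@@H](O[Si](C)(C)C)c1ccoc1[Si](C)(C)C
F3 | step 2 | (1R)-1-[2-(trimethylsilyl)furan-3-yl]butan-1-ol | CCC[C@@H](O)c1ccoc1[Si](C)(C)C
F4 | step 2 | 5-hydroxy-3-[(1R)-1-hydroxybutyl]furan-2(5H)-one | CCC[C@@H](O)C1=CC(O)OC1=O
F5 | step 2 | 3,4-dibromo-5-hydroxy-3-[(1R)-1-hydroxybutyl]oxolan-2-one (mixture of ring diastereomers) | CCC[C@@H](O)C1(Br)C(Br)C(O)OC1=O
F6 | step 4 | tert-butyl (2E)-3-bromo-2-[(1R)-1-hydroxybutyl]-4-oxobut-2-enoate | CCC[C@@H](O)/C(C(=O)OC(C)(C)C)=C(\Br)C=O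
F7 | step 4 | tert-butyl (2E)-3-bromo-2-[(1R)-1-hydroxybutyl]pent-2-en-4-ynoate | CCC[C@@H](O)/C(C(=O)OC(C)(C)C)=C(\Br)C#C
F8 | step 5 | (2E,4E)-3,4,5-tribromo-2-[(1R)-1-hydroxybutyl]penta-2,4-dienoic acid | CCC[C@@H](O)/C(C(O)=O)=C(\Br)/C(Br)=C\Br
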